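| flask | Za | Zb | remark | time |
|---|---|---|---|---|
| Thursday's | 0.058 M | 2 equiv | run made earlier |  |
| Friday's | 0.081 M | 2 equiv | run made earlier |  |
| Monday's | 0.13 M | 2 equiv | run made earlier |  |
| Tuesday's | 0.058 M | 1 equiv | run made earlier |  |
| winter | 0.058 M | 2.00 equiv (fed, over 2.5 d) | all else is in the flask from the start; the feed brings no volume worth counting | 6.0 d |
| summer | 0.058 M | 2.00 equiv | everything together at the start | 6.0 d |
| dawn | 0.058 M (fed, over 2.5 d) | 2.00 equiv | all else is in the flask from the start; the feed brings no volume worth counting | 6.0 d |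

| run | time / d | Zj / % | Za / % |
|---|---|---|---|
| Thursday's | 1.67 | 45.2 | 1.1 |
| Thursday's | 3.00 | 48.4 | 0.7 |
| Thursday's | 5.00 | 51.3 | 0 |
| Thursday's | 6.00 | 52.0 | 2.6 |
| Friday's | 0.833 | 50.2 | 1.6 |
| Friday's | 2.00 | 53.8 | 2.3 |
| Friday's | 4.00 | 56.0 | 0.7 |
| Friday's | 6.00 | 60.9 | 0 |
| Monday's | 1.67 | 64.2 | 2.0 |
| Monday's | 3.00 | 66.4 | 0 |
| Monday's | 5.00 | 68.3 | 0 |
| Monday's | 6.00 | 70.0 | 0 |
| Tuesday's | 0.500 | 23.5 | 7.4 |
| Tuesday's | 1.04 | 27.6 | 0.9 |
| Tuesday's | 2.50 | 29.1 | 1.9 |
| Tuesday's | 6.00 | 34.2 | 0.1 |

(scatter of a reading: 1 percentage point)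

- the best flask by amount of Zj, in percent of the Za charged; "all alike" if 1.5 percentage points covers them all (winter / summer / dawn / all alike)
- amount of Zj at the end, in percent of the Za charged, winter
- amount of Zj at the end, in percent of the Za charged, summer
- amount of Zj at the end, in percent of the Za charged, dawn

- a reading or a percentage of Zj counts all its forms, free or not

The constant to read first is 0.542 from Thursday's run: this is the odds per equivalent, a selectivity factor taken from end yields, namely the fraction of the charge found as Zj over the fraction not so found, per equivalent of Zb. Tuesday's run, with half the Zb, gives 0.520, so as read at this Za charge and at 6.00 d, the odds follow the Zb. You also need the life of Za: Tuesday's run has 7.4 % left at 0.500 d, which reads as one turnover, a fall by a factor e, in 0.192 d.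

Now turn the question round: on my reckoning, winter stands level with summer if its Zb is in within about one turnover of Za. But count the turnovers in its feed:

feed time / Za life = 13.0

You see that this is far above one, so one Za life in winter meets about 0.154 equivalents:

odds = 0.0832, share = 7.68 %

This is my own figure, and it counts no later gain. In dawn the Zb stands ready from the start, so this count does not part dawn from summer.

The forecast names summer, with 21 % for winter, 52.3 % for summer and 50.5 % for dawn, and says of winter “Za dies before Zb arrives”.

The flasks give 23.9 % in winter, 52.9 % in summer and 50.9 % in dawn, so summer is best, as forecast, and you should charge the Zb at the start.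

    Za → Zc (k = 0.00105 /min)
    Za + Zb → Zj (k = 0.0197 /M/min)
    Zc ⇌ Zd (K = 0.358, k = 1.11 × 10⁻⁴ /min)
    Zd ⇌ Ze (K = 0.100, k = 4.06 × 10⁻⁴ /min)
    Ze → Zf (k = 4.11 × 10⁻⁴ /min)
    Zf ⇌ Zg (K = 0.850, k = 1.49 × 10⁻⁴ /min)
    Za ⇌ Zh (K = 13.0, k = 0.00191 /min)
    Zk ⇌ Zj, rate k8*(cs8 - [Zj]) while solid is left; crystals form when [Zj] > cs8 (solubility = 39.0 mM, k = 0.342 /min)

Carry the 0.542 back to summer, with its 2.00 equiv of Zb:

odds = 1.08, share = 52.0 %

Then carry it to the neighbouring flask, summer with 3.40 equiv of Zb:

odds = 1.84, share = 64.8 %

That flask gives 67.1 %.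

Readings and results are calculated with constants of no real substance; the scatter is artificial.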